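**Retrosynthetic overview**
- No ring is formed. The naphthoquinone comes from menadione, is carried as its 1,4-dimethyl ether and is released last with CAN.
- Key disconnection C4′–C5′: the aldehyde carbon of (S)-citronellal is used as an alkyl-carbanion equivalent (its N–H hydrazone, carbonyl umpolung) and joined to the E-allylic carbonate of the head under Pd(0). N2 leaves and C5′ ends as CH2.
- Head: chloromethylated dimethoxy-methylnaphthalene plus the alkenylalane from propargyl alcohol; syn-carboalumination fixes C2′=C3′ as E.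
- Tail: C12′–C13′ and C20′–C21′ by two rounds of SeO2 ω-oxidation, bromide formation and allylbarium coupling (geranyl, then farnesyl).
- C7′ comes from citronellal and is never touched.

Assumption: side-chain carbons are numbered C1′–C32′ from the ring; the stereocentre keeps the spatial arrangement of (S)-citronellal throughout and is labelled R in 12–23 only because the CIP priorities of its two chain arms swap.

**Step 1**
Reactants: 1 menadione
Product: 3 1,4-dimethoxy-2-methylnaphthalene, via menadiol 2 (not isolated)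
Conditions: Na2S2O4, THF/H2O, rt; then KOH, Bu4NBr (cat.), Me2SO4, rt
Reagents that add atoms: dimethyl sulfate, COS(=O)(=O)OC
Why: Dithionite reduction followed in the same pot by Williamson O-methylation masks the quinone, which would not survive hydrazine, organoaluminium or organobarium reagents.

**Step 2**
Reactants: 3 1,4-dimethoxy-2-methylnaphthalene
Product: 4 2-(chloromethyl)-1,4-dimethoxy-3-methylnaphthalene
Conditions: (CH2O)n, conc. HCl/HCl(g), 1,4-dioxane, 60 °C
Reagents that add atoms: formaldehyde (as paraformaldehyde), C=O; hydrogen chloride, Cl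
Why: Blanc chloromethylation, an electrophilic aromatic substitution that can only go to C3, the one free position of the doubly activated ring.

**Step 3**
Reactants: 4 2-(chloromethyl)-1,4-dimethoxy-3-methylnaphthalene; 5 propargyl alcohol
Product: 7 (2E)-4-(1,4-dimethoxy-3-methylnaphthalen-2-yl)-2-methylbut-2-en-1-ol, via alkenylalane 6 (not isolated)
Conditions: 5, Me3Al (3 equiv), Cp2ZrCl2 (0.25 equiv), CH2Cl2, 0 °C to rt; then 4, Ni(0) [NiCl2(PPh3)2 + 2 n-BuLi, 5 mol%], THF, rt; aq. HCl work-up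
Reagents that add atoms: trimethylaluminium, C[Al](C)C
Why: Negishi zirconium-catalysed syn-methylalumination of the alkyne (Me to the inner carbon, Al and Me cis) and nickel-catalysed alkenylalane–benzylic chloride cross-coupling with retention give C2′=C3′ as the E isomer only.

**Step 4**
Reactants: 7 (2E)-4-(1,4-dimethoxy-3-methylnaphthalen-2-yl)-2-methylbut-2-en-1-ol
Product: 8 (2E)-4-(1,4-dimethoxy-3-methylnaphthalen-2-yl)-2-methylbut-2-en-1-yl methyl carbonate
Conditions: ClCO2Me, pyridine, CH2Cl2, 0 °C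
Reagents that add atoms: methyl chloroformate, COC(=O)Cl
Why: Acylation of the primary allylic alcohol gives a Tsuji–Trost leaving group that releases its own base (methoxide) and CO2 on ionisation.

**Step 5 (key step)**
Reactants: 8 (2E)-4-(1,4-dimethoxy-3-methylnaphthalen-2-yl)-2-methylbut-2-en-1-yl methyl carbonate; 9 (S)-citronellal
Product: 12 1,4-dimethoxy-2-methyl-3-[(2E,7R)-3,7,11-trimethyldodeca-2,10-dien-1-yl]naphthalene, via citronellal hydrazone 10 (not isolated), via alkyl diazene 11 (not isolated)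
Conditions: 9 (1.3 equiv), N2H4·H2O (1.3 equiv), THF, rt, then 4 Å MS; add 8, [Pd(allyl)Cl]2 (2.5 mol%), Xantphos (6 mol%), LiOt-Bu (20 mol%), THF, 50 °C
Reagents that add atoms: none
Why: Proposed new method: the N–H hydrazone 10 makes the aldehyde carbon C5′ nucleophilic (carbonyl umpolung, an alkyl-carbanion equivalent), so two natively electrophilic carbons are joined: Pd(0) ionises 8 to a π-allyl complex and methoxide, the deprotonated hydrazone binds Pd through nitrogen and its azomethine carbon is delivered to the unhindered CH2 terminus C4′ to give diazene 11, which loses N2 by base-mediated Wolff–Kishner-type denitrogenation so that C5′ ends as CH2; the closest known reaction type is the Pd-catalysed Tsuji–Trost allylic alkylation with N-unsubstituted hydrazones as unstabilised carbanion surrogates, extended here to an enolisable aliphatic hydrazone and a 2-methyl-substituted allyl unit; no new stereocentre survives, C7′ comes unchanged from 9 and the E alkene from 8.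

**Step 6**
Reactants: 12 1,4-dimethoxy-2-methyl-3-[(2E,7R)-3,7,11-trimethyldodeca-2,10-dien-1-yl]naphthalene
Product: 13 (2E,6R,10E)-12-(1,4-dimethoxy-3-methylnaphthalen-2-yl)-2,6,10-trimethyldodeca-2,10-dien-1-ol
Conditions: SeO2 (0.3 equiv), t-BuOOH (3 equiv), salicylic acid (cat.), CH2Cl2, rt
Reagents that add atoms: tert-butyl hydroperoxide, CC(C)(C)OO (oxygen source, delivered through catalytic selenium dioxide, O=[Se]=O)
Why: Sharpless SeO2/t-BuOOH allylic oxidation (ene reaction, then [2,3]-sigmatropic shift) hydroxylates the E-methyl of the terminal isopropylidene, which defines C10′=C11′ as E.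

**Step 7**
Reactants: 13 (2E,6R,10E)-12-(1,4-dimethoxy-3-methylnaphthalen-2-yl)-2,6,10-trimethyldodeca-2,10-dien-1-ol
Product: 14 2-[(2E,7R,10E)-12-bromo-3,7,11-trimethyldodeca-2,10-dien-1-yl]-1,4-dimethoxy-3-methylnaphthalene
Conditions: CBr4, PPh3, CH2Cl2, 0 °C
Reagents that add atoms: carbon tetrabromide, BrC(Br)(Br)Br
Why: Appel reaction, an SN2 displacement at the primary allylic CH2 that leaves the alkene geometry alone.

**Step 8**
Reactants: 14 2-[(2E,7R,10E)-12-bromo-3,7,11-trimethyldodeca-2,10-dien-1-yl]-1,4-dimethoxy-3-methylnaphthalene; 15 geranyl chloride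
Product: 17 1,4-dimethoxy-2-methyl-3-[(2E,7R,10E,14E)-3,7,11,15,19-pentamethylicosa-2,10,14,18-tetraen-1-yl]naphthalene, via geranylbarium chloride 16 (not isolated)
Conditions: BaI2, lithium biphenylide (2 equiv), THF, rt (active Ba); 15, −78 °C; then 14, −78 °C
Reagents that add atoms: none
Why: Yamamoto allylbarium cross-coupling: the configurationally stable geranylbarium reagent attacks the allylic bromide α to α′ (SN2) with retention of both E alkenes, forming C12′–C13′.

**Step 9**
Reactants: 17 1,4-dimethoxy-2-methyl-3-[(2E,7R,10E,14E)-3,7,11,15,19-pentamethylicosa-2,10,14,18-tetraen-1-yl]naphthalene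
Product: 18 (2E,6E,10E,14R,18E)-20-(1,4-dimethoxy-3-methylnaphthalen-2-yl)-2,6,10,14,18-pentamethylicosa-2,6,10,18-tetraen-1-ol
Conditions: SeO2 (0.3 equiv), t-BuOOH (3 equiv), salicylic acid (cat.), CH2Cl2, 0 °C to rt, stopped at partial conversion
Reagents that add atoms: tert-butyl hydroperoxide, CC(C)(C)OO (oxygen source, delivered through catalytic selenium dioxide, O=[Se]=O)
Why: Sharpless SeO2 allylic oxidation again favours the E-methyl of the least hindered, terminal trisubstituted alkene, defining C18′=C19′ as E.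

**Step 10**
Reactants: 18 (2E,6E,10E,14R,18E)-20-(1,4-dimethoxy-3-methylnaphthalen-2-yl)-2,6,10,14,18-pentamethylicosa-2,6,10,18-tetraen-1-ol
Product: 19 2-[(2E,7R,10E,14E,18E)-20-bromo-3,7,11,15,19-pentamethylicosa-2,10,14,18-tetraen-1-yl]-1,4-dimethoxy-3-methylnaphthalene
Conditions: CBr4, PPh3, CH2Cl2, 0 °C
Reagents that add atoms: carbon tetrabromide, BrC(Br)(Br)Br
Why: Appel reaction at the primary allylic alcohol, SN2, geometry retained.

**Step 11**
Reactants: 19 2-[(2E,7R,10E,14E,18E)-20-bromo-3,7,11,15,19-pentamethylicosa-2,10,14,18-tetraen-1-yl]-1,4-dimethoxy-3-methylnaphthalene; 20 (2E,6E)-farnesyl chloride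
Product: 22 1,4-dimethoxy-2-methyl-3-[(2E,7R,10E,14E,18E,22E,26E)-3,7,11,15,19,23,27,31-octamethyldotriaconta-2,10,14,18,22,26,30-heptaen-1-yl]naphthalene, via farnesylbarium chloride 21 (not isolated)
Conditions: BaI2, lithium biphenylide (2 equiv), THF, rt; 20, −78 °C; then 19, −78 °C
Reagents that add atoms: none
Why: Second Yamamoto allylbarium α,α′ cross-coupling forms C20′–C21′ and brings in the last three isoprene units with their E geometry intact.

**Step 12**
Reactants: 22 1,4-dimethoxy-2-methyl-3-[(2E,7R,10E,14E,18E,22E,26E)-3,7,11,15,19,23,27,31-octamethyldotriaconta-2,10,14,18,22,26,30-heptaen-1-yl]naphthalene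
Product: 23 2-methyl-3-[(2E,7R,10E,14E,18E,22E,26E)-3,7,11,15,19,23,27,31-octamethyldotriaconta-2,10,14,18,22,26,30-heptaen-1-yl]naphthalene-1,4-dione
Conditions: (NH4)2Ce(NO3)6 (2.5 equiv), MeCN/CH2Cl2/H2O, 0 °C
Reagents that add atoms: water, O
Why: CAN oxidative demethylation of the 1,4-dimethoxyarene (arene radical cation, water adds at the ipso carbons, methanol leaves) gives the quinone without touching the isolated trisubstituted alkenes or C7′.

**Compound list**
1 | menadione (2-methylnaphthalene-1,4-dione) | CC1=CC(=O)c2ccccc2C1=O | starting material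
2 | menadiol (2-methylnaphthalene-1,4-diol) | Cc1cc(O)c2ccccc2c1O | intermediate
3 | 1,4-dimethoxy-2-methylnaphthalene | COc1cc(C)c(OC)c2ccccc12 | intermediate
4 | 2-(chloromethyl)-1,4-dimethoxy-3-methylnaphthalene | COc1c(C)c(CCl)c(OC)c2ccccc12 | intermediate
5 | propargyl alcohol (prop-2-yn-1-ol) | OCC#C | starting material
6 | alkenylalane, dimethyl[(1E)-3-(dimethylalumanyloxy)-2-methylprop-1-en-1-yl]alumane | C[Al](C)/C=C(C)/CO[Al](C)C | intermediate
7 | (2E)-4-(1,4-dimethoxy-3-methylnaphthalen-2-yl)-2-methylbut-2-en-1-ol | COc1c(C)c(C/C=C(\C)CO)c(OC)c2ccccc12 | intermediate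
8 | (2E)-4-(1,4-dimethoxy-3-methylnaphthalen-2-yl)-2-methylbut-2-en-1-yl methyl carbonate | COC(=O)OC/C(C)=C/Cc1c(C)c(OC)c2ccccc2c1OC | intermediate
9 | (S)-(−)-citronellal, (3S)-3,7-dimethyloct-6-enal | CC(C)=CCC[C@H](C)CC=O | starting material
10 | citronellal hydrazone, [(1E,3S)-3,7-dimethyloct-6-en-1-ylidene]hydrazine | CC(C)=CCC[C@H](C)C/C=N/N | intermediate
11 | alkyl diazene: 12 carrying –N=NH at C5′ (both C5′ epimers, C7′ arrangement as in 9) | CC(C)=CCC[C@H](C)CC(N=N)C/C(C)=C/Cc1c(C)c(OC)c2ccccc2c1OC | intermediate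
12 | 1,4-dimethoxy-2-methyl-3-[(2E,7R)-3,7,11-trimethyldodeca-2,10-dien-1-yl]naphthalene | CC(C)=CCC[C@H](C)CCC/C(C)=C/Cc1c(C)c(OC)c2ccccc2c1OC | intermediate
13 | (2E,6R,10E)-12-(1,4-dimethoxy-3-methylnaphthalen-2-yl)-2,6,10-trimethyldodeca-2,10-dien-1-ol | OC/C(C)=C/CC[C@H](C)CCC/C(C)=C/Cc1c(C)c(OC)c2ccccc2c1OC | intermediate
14 | 2-[(2E,7R,10E)-12-bromo-3,7,11-trimethyldodeca-2,10-dien-1-yl]-1,4-dimethoxy-3-methylnaphthalene | BrC/C(C)=C/CC[C@H](C)CCC/C(C)=C/Cc1c(C)c(OC)c2ccccc2c1OC | intermediate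
15 | geranyl chloride, (2E)-1-chloro-3,7-dimethylocta-2,6-diene | CC(C)=CCC/C(C)=C/CCl | starting material
16 | geranylbarium chloride | CC(C)=CCC/C(C)=C/C[Ba]Cl | intermediate
17 | 1,4-dimethoxy-2-methyl-3-[(2E,7R,10E,14E)-3,7,11,15,19-pentamethylicosa-2,10,14,18-tetraen-1-yl]naphthalene | CC(C)=CCC/C(C)=C/CC/C(C)=C/CC[C@H](C)CCC/C(C)=C/Cc1c(C)c(OC)c2ccccc2c1OC | intermediate
18 | (2E,6E,10E,14R,18E)-20-(1,4-dimethoxy-3-methylnaphthalen-2-yl)-2,6,10,14,18-pentamethylicosa-2,6,10,18-tetraen-1-ol | OC/C(C)=C/CC/C(C)=C/CC/C(C)=C/CC[C@H](C)CCC/C(C)=C/Cc1c(C)c(OC)c2ccccc2c1OC | intermediate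
19 | 2-[(2E,7R,10E,14E,18E)-20-bromo-3,7,11,15,19-pentamethylicosa-2,10,14,18-tetraen-1-yl]-1,4-dimethoxy-3-methylnaphthalene | BrC/C(C)=C/CC/C(C)=C/CC/C(C)=C/CC[C@H](C)CCC/C(C)=C/Cc1c(C)c(OC)c2ccccc2c1OC | intermediate
20 | (2E,6E)-farnesyl chloride, (2E,6E)-1-chloro-3,7,11-trimethyldodeca-2,6,10-triene | CC(C)=CCC/C(C)=C/CC/C(C)=C/CCl | starting material
21 | farnesylbarium chloride | CC(C)=CCC/C(C)=C/CC/C(C)=C/C[Ba]Cl | intermediate
22 | 1,4-dimethoxy-2-methyl-3-[(2E,7R,10E,14E,18E,22E,26E)-3,7,11,15,19,23,27,31-octamethyldotriaconta-2,10,14,18,22,26,30-heptaen-1-yl]naphthalene | CC(C)=CCC/C(C)=C/CC/C(C)=C/CC/C(C)=C/CC/C(C)=C/CC/C(C)=C/CC[C@H](C)CCC/C(C)=C/Cc1c(C)c(OC)c2ccccc2c1OC | intermediate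
23 | 2-methyl-3-[(2E,7R,10E,14E,18E,22E,26E)-3,7,11,15,19,23,27,31-octamethyldotriaconta-2,10,14,18,22,26,30-heptaen-1-yl]naphthalene-1,4-dione (CNP0107344.1) | CC(C)=CCC/C(C)=C/CC/C(C)=C/CC/C(C)=C/CC/C(C)=C/CC/C(C)=C/CC[C@H](C)CCC/C(C)=C/CC1=C(C)C(=O)c2ccccc2C1=O | target

**Step count and risk**
Total steps: 12. Longest linear sequence: 12 (menadione 1 to 23); counted from (S)-citronellal 9 it is 8.

Three steps most likely to fail:

Step 5. The Pd-bound hydrazone may attack the substituted allyl terminus (branched isomer), the 2-methyl π-allyl may partly lose E geometry, and N-allylation or plain Wolff–Kishner reduction of 10 may compete. The fallback sets out from alcohol 7 and citronellal 9 and comes back at 12. It keeps the C4′–C5′ bond and the polarity reversal but uses a stoichiometric SN2 alkylation of a sulfur-stabilised acyl-anion equivalent. An Appel reaction on 7 gives 2-[(2E)-4-bromo-3-methylbut-2-en-1-yl]-1,4-dimethoxy-3-methylnaphthalene F1. Aldehyde 9 with propane-1,3-dithiol (MgBr2·OEt2, Et2O, 0 °C, mild enough to avoid carbonyl-ene cyclisation) gives 2-[(2S)-2,6-dimethylhept-5-en-1-yl]-1,3-dithiane F2. Lithiation (n-BuLi, THF, −30 °C) and addition of F1 give 2-[(2S)-2,6-dimethylhept-5-en-1-yl]-2-[(2E)-4-(1,4-dimethoxy-3-methylnaphthalen-2-yl)-2-methylbut-2-en-1-yl]-1,3-dithiane F3. Radical desulfurisation (Bu3SnH, AIBN, toluene, reflux) then gives 12.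

Step 9. SeO2 must pick the terminal alkene among four trisubstituted alkenes, so a low yield and regioisomeric alcohols are likely. The fallback sets out from bromide 14 and geranyl chloride 15 and comes back at 18. It moves the oxidation onto the C10 building block. SeO2/t-BuOOH on 15, whose 2,3-alkene is deactivated by the allylic chloride, gives (2E,6E)-8-chloro-2,6-dimethylocta-2,6-dien-1-ol F4. TBSCl/imidazole gives tert-butyl{[(2E,6E)-8-chloro-2,6-dimethylocta-2,6-dien-1-yl]oxy}dimethylsilane F5. Its barium reagent (as in step 8) couples with 14 to give tert-butyl{[(2E,6E,10E,14R,18E)-20-(1,4-dimethoxy-3-methylnaphthalen-2-yl)-2,6,10,14,18-pentamethylicosa-2,6,10,18-tetraen-1-yl]oxy}dimethylsilane F6, and TBAF in THF gives 18.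

Step 11 (the same concern applies to step 8). Active barium is delicate, and α/γ scrambling or Wurtz homocoupling of the precious bromide would be costly here. The fallback sets out from bromide 19 and farnesyl chloride 20 and comes back at 22. It replaces the organometallic by a sulfone-stabilised allyl anion. PhSO2Na in DMF converts 20 into {[(2E,6E)-3,7,11-trimethyldodeca-2,6,10-trien-1-yl]sulfonyl}benzene F7. Deprotonation (n-BuLi, THF/HMPA, −78 °C) and alkylation with 19 give 2-[(2E,7R,10E,14E,18E,22E,26E)-3,7,11,15,19,23,27,31-octamethyl-21-(phenylsulfonyl)dotriaconta-2,10,14,18,22,26,30-heptaen-1-yl]-1,4-dimethoxy-3-methylnaphthalene F8. Reductive desulfonylation (PdCl2(dppp) cat., LiEt3BH, THF, 0 °C) gives 22.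

**Further compounds**
F1 | step 5 | 2-[(2E)-4-bromo-3-methylbut-2-en-1-yl]-1,4-dimethoxy-3-methylnaphthalene | COc1c(C)c(C/C=C(\C)CBr)c(OC)c2ccccc12
F2 | step 5 | 2-[(2S)-2,6-dimethylhept-5-en-1-yl]-1,3-dithiane | CC(C)=CCC[C@H](C)CC1SCCCS1
F3 | step 5 | 2-[(2S)-2,6-dimethylhept-5-en-1-yl]-2-[(2E)-4-(1,4-dimethoxy-3-methylnaphthalen-2-yl)-2-methylbut-2-en-1-yl]-1,3-dithiane | CC(C)=CCC[C@H](C)CC1(C/C(C)=C/Cc2c(C)c(OC)c3ccccc3c2OC)SCCCS1
F4 | step 9 | (2E,6E)-8-chloro-2,6-dimethylocta-2,6-dien-1-ol | OC/C(C)=C/CC/C(C)=C/CCl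
F5 | step 9 | tert-butyl{[(2E,6E)-8-chloro-2,6-dimethylocta-2,6-dien-1-yl]oxy}dimethylsilane | CC(C)(C)[Si](C)(C)OC/C(C)=C/CC/C(C)=C/CCl
F6 | step 9 | tert-butyl{[(2E,6E,10E,14R,18E)-20-(1,4-dimethoxy-3-methylnaphthalen-2-yl)-2,6,10,14,18-pentamethylicosa-2,6,10,18-tetraen-1-yl]oxy}dimethylsilane | CC(C)(C)[Si](C)(C)OC/C(C)=C/CC/C(C)=C/CC/C(C)=C/CC[C@H](C)CCC/C(C)=C/Cc1c(C)c(OC)c2ccccc2c1OC
F7 | step 11 | {[(2E,6E)-3,7,11-trimethyldodeca-2,6,10-trien-1-yl]sulfonyl}benzene | CC(C)=CCC/C(C)=C/CC/C(C)=C/CS(=O)(=O)c1ccccc1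
F8 | step 11 | 2-[(2E,7R,10E,14E,18E,22E,26E)-3,7,11,15,19,23,27,31-octamethyl-21-(phenylsulfonyl)dotriaconta-2,10,14,18,22,26,30-heptaen-1-yl]-1,4-dimethoxy-3-methylnaphthalene (both C21′ epimers) | CC(C)=CCC/C(C)=C/CC/C(C)=C/C(C/C(C)=C/CC/C(C)=C/CC/C(C)=C/CC[C@H](C)CCC/C(C)=C/Cc1c(C)c(OC)c2ccccc2c1OC)S(=O)(=O)c1ccccc1
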